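(The earlier runs and the new flask are simulated from invented constants.)

Time is the first thing the earlier runs show: both stop moving at about 4.00 min, though the red run holds 1 equiv of coupling partner and the blue run 6.1 equiv.

| setting | red | blue | east | north-east |
|---|---|---|---|---|
| solid substrate | 0.24 M | 0.24 M | 0.24 M | 0.24 M |
| coupling partner | 1 equiv | 6.1 equiv | 0.800 equiv | 4.00 equiv |
| remark | run made earlier | run made earlier |  |  |
| time |  |  | 20 min | 20 min |

| run | time / min | tetra adduct / % | double product / % |
|---|---|---|---|
| red | 1.00 | 0 | 2 |
| red | 1.50 | 0 | 6 |
| red | 2.50 | 0 | 6 |
| red | 4.00 | 0 | 10 |
| red | 6.00 | 0 | 10 |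
| red | 10.0 | 0 | 11 |
| red | 15.0 | 0 | 8 |
| blue | 0.833 | 14 | 16 |
| blue | 2.00 | 33 | 25 |
| blue | 4.00 | 46 | 21 |
| blue | 6.00 | 46 | 22 |
| blue | 8.00 | 45 | 20 |
| blue | 12.0 | 45 | 22 |
| blue | 15.0 | 46 | 21 |

(standard deviation of a reading: 1.5 percentage points)

- solid substrate is a solid; its amount is given per volume of the solution
- at the start none of the solid substrate is in solution

- which of these holds the largest part of the solid substrate at the end of east (tris adduct / solid substrate / double product / mono adduct / tetra adduct)
- which of these holds the largest part of the solid substrate at the end of north-east (tris adduct / solid substrate / double product / mono adduct / tetra adduct)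
- final tetra adduct in north-east, as a percentage of the solid substrate charged

We suppose that the partner disappears on a clock of its own, so that the exposure of a site grows in proportion to the charge. Each of the 4 sites on the substrate then stays empty with a pseudo-first-order share, exp(-exposure). In the blue run, tetra adduct averages 45.6% from 4.00 min on. On that supposition, taking the square root twice gives 82.2% of sites filled in the blue run. Dividing ln(1/empty share) by the charge gives 0.283, the exposure per equivalent. For north-east, 4.00 equiv then gives an exposure of 1.13, so we reckon 67.7% of sites filled and tetra adduct at 21.0%, our number.

The weak link is the proportion, so we try it on the other run. At 1 equiv it predicts 0.368% tetra adduct, less than the scatter of 1.5 percentage points, and the red readings show 0%.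

The forecast names solid substrate for east and double product for north-east, with 20% tetra adduct (range 12% to 30%), holding that “partner, or its activity, is probably lost on a fixed timescale”. Its number lies just below ours.

    starting material + coupling partner → mono adduct (k = 0.0530 /M/s)
    coupling partner + mono adduct → double product (k = 0.0850 /M/s)
    coupling partner + double product → tris adduct (k = 0.0510 /M/s)
    coupling partner + tris adduct → tetra adduct (k = 0.0680 /M/s)
    solid substrate ⇌ starting material, rate k5*(cs5 - [starting material]) while solid is left; crystals form when [starting material] > cs5 (solubility = 0.110 M, k = 0.0640 /s)
    coupling partner → decomposed reagent (k = 0.00870 /s)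

Of the species asked about, east ends with solid substrate at 30.5% on top, north-east with double product at 26.0%, and north-east holds tetra adduct at 19.4%, which is 1.6 points below our number. In the same flask as north-east but with 6.80 equiv of coupling partner, the same exposure per equivalent gives 53.2% tetra adduct against a simulated 55.4%. North-east has come to rest early: at 10.0 min its coupling partner is 0% and its tetra adduct 19.4%. A longer run makes no difference to its tetra adduct: at ten times the asked time, 200 min, tetra adduct in north-east stands at 19.4%.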